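**Retrosynthetic overview**
- 19 has two rings. The veratryl ring is bought (in 1). The cyclohexa-2,5-dienone ring (C1 = C=O, C2 = allyl carbon, C4 = quaternary carbon) is the only ring made, and it is closed in the last step.
- Enabling feature: C4 is bonded to both β-carbons (C3 and C5) of the C1 carbonyl. The six ring atoms C3=C2–C1(O)=C6–C5=C4 are therefore those of a 3-oxidohexatriene, and C5–OMe is a β-alkoxy-enone oxygen that an ynone takes up from methoxide.
- Key disconnection C3–C4: the ion-paired trienolate 17 undergoes disrotatory 6π closure and then loses a C3 methoxide. Removing MeOH at C5 and adding it back at C3 leads to the acyclic ynone acetal 14 (= 19 + MeOH), whose stereocentres and alkene geometries do not matter.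
- C1–C6 disconnection of 14: lithium acetylide 13 plus Weinreb amide 12.
- 7 (C4–C6 and the side chain) comes from 1, 2, 4 and MeI. 12 (C1–C3 and the allyl group) comes from 8 and 9.

Key step: step 7

Remark: C1–C6 are the dienone locants of 19 and are used for the same atoms in all precursors. The sense of induction of the ammonium cation in step 7 cannot be derived from precedent, so the first run shows which of the two commercial catalyst antipodes leads to 19.

**Step 1**
Reactants: 1 3,4-dimethoxybenzaldehyde; 2 propanal
Product: 3 (E)-3-(3,4-dimethoxyphenyl)-2-methylprop-2-enal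
Conditions: NaOH (cat.), MeOH–H2O, slow addition of 2, 0 °C → rt
Reagents that add atoms: none
Why: Claisen–Schmidt (crossed aldol) condensation of a non-enolisable aldehyde, in which reversible aldol addition and E1cB dehydration should give the thermodynamic E enal (aryl trans to CHO).

**Step 2**
Reactants: 3 (E)-3-(3,4-dimethoxyphenyl)-2-methylprop-2-enal; 4 ethynylmagnesium bromide
Product: 5 rac-(E)-1-(3,4-dimethoxyphenyl)-2-methylpent-1-en-4-yn-3-ol
Conditions: THF, −20 → 0 °C; aqueous work-up
Reagents that add atoms: none
Why: Grignard 1,2-addition of the hard acetylide to the enal, in which the new carbinol centre may stay racemic because it is planarised in step 7.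

**Step 3**
Reactants: 5 rac-(E)-1-(3,4-dimethoxyphenyl)-2-methylpent-1-en-4-yn-3-ol
Product: 7 rac-(E)-1,2-dimethoxy-4-(3-methoxy-2-methylpent-1-en-4-yn-1-yl)benzene, via sodium alkoxide 6 (not isolated)
Conditions: NaH, THF, 0 °C; then MeI, 0 °C → rt
Reagents that add atoms: iodomethane, CI
Why: Williamson ether synthesis under basic conditions, which avoids ionisation of the electron-rich cinnamyl-type carbinol.

**Step 4**
Reactants: 8 methyl 3,3-dimethoxypropanoate; 9 allyl bromide
Product: 11 rac-methyl 2-(dimethoxymethyl)pent-4-enoate, via lithium enolate 10 (not isolated)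
Conditions: LDA (commercial solution), THF, −78 °C; then 9, DMPU, −78 → −40 °C
Reagents that add atoms: none
Why: SN2 alkylation of a lithium ester enolate with an allylic bromide at a temperature where β-elimination of methoxide is slow, giving a racemic centre that is erased in step 7.

**Step 5**
Reactants: 11 rac-methyl 2-(dimethoxymethyl)pent-4-enoate
Product: 12 rac-2-(dimethoxymethyl)-N-methoxy-N-methylpent-4-enamide
Conditions: MeNH(OMe)·HCl, i-PrMgCl, THF, −20 → 0 °C
Reagents that add atoms: N,O-dimethylhydroxylamine hydrochloride, CNOC.Cl
Why: Weinreb amide synthesis by aminolysis of the ester with the chloromagnesium amide, which should leave the acetal and the alkene untouched at low temperature.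

**Step 6**
Reactants: 7 rac-(E)-1,2-dimethoxy-4-(3-methoxy-2-methylpent-1-en-4-yn-1-yl)benzene; 12 rac-2-(dimethoxymethyl)-N-methoxy-N-methylpent-4-enamide
Product: 14 (E)-10-(3,4-dimethoxyphenyl)-4-(dimethoxymethyl)-8-methoxy-9-methyldeca-1,9-dien-6-yn-5-one (mixture of all four stereoisomers), via lithium acetylide 13 (not isolated)
Conditions: 7, n-BuLi, THF, −78 °C; then 12, −78 → −30 °C; AcOH, −78 °C
Reagents that add atoms: none
Why: Weinreb ketone synthesis, in which the acetylide adds only once and the cold acidic quench releases the base-sensitive ynone only when no base is left.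

**Step 7**
Reactants: 14 (E)-10-(3,4-dimethoxyphenyl)-4-(dimethoxymethyl)-8-methoxy-9-methyldeca-1,9-dien-6-yn-5-one
Product: 19 (S)-2-allyl-4-[(E)-1-(3,4-dimethoxyphenyl)prop-1-en-2-yl]-4,5-dimethoxycyclohexa-2,5-dien-1-one, via methoxymethylene ynone 15 (not isolated), via bis-enol-ether dienone 16 (not isolated), via ammonium trienolate 17 (not isolated), via cyclised dienolate 18 (not isolated)
Conditions: 3,4,5-trifluorophenyl-NAS bromide (10 mol %, antipode that gives 19), KOMe (8 mol %), toluene, Ar, 0 °C → rt
Reagents that add atoms: none
Why: Proposed new method: the only soluble base is the chiral ammonium methoxide made from the catalyst and KOMe; it expels MeOH from the β-keto acetal (E1cB, 15), adds to the ynone at C5 (oxa-Michael, 16) and removes the doubly allylic C4–H, so that all four stereoisomers of 14 and all E/Z and prototropic isomers of 15 and 16 drain into one planar, ion-paired 3-oxidohexatriene 17. Thermal disrotatory 6π electrocyclisation of 17 closes the six-membered ring through the C3–C4 bond (formally 6-endo-trig at C3) to the dienolate 18, whose fast, irreversible E1cB loss of the C3 methoxide gives 19 and returns the ammonium methoxide, so that methoxide is relayed from C3 to C5 and the balance is only the loss of one MeOH. Closest known reaction types: the base-catalysed phorone-to-isophorone cyclisation and the oxyanion-accelerated electrocyclisation of 3-oxidohexatrienes for the closure, and the chiral-ammonium-catalysed 6π electrocyclisation of 2-azapentadienyl anions for the ion-pair control; new is the transfer to an all-carbon trienolate that creates a fully substituted ether carbon. C4, the only new stereocentre that survives, is set in the closure: the arylpropenyl group takes the outside and the small OMe the inside position at C4, so the configuration follows from the sense of the helix alone, and this is chosen by the C2-symmetric cation that is bound at the C1 oxide and can stack its electron-poor trifluorophenyl rings on the electron-rich veratryl group. The step needs periselectivity, regioselectivity for C5–OMe and retention of the E side chain: bonding from C6 or from the benzylic terminus would give a four- or an eight-membered ring (the 8π mode needs the arylpropenyl group inside), the polarity of the ynone puts methoxide on C5 only, and the E geometry is the thermodynamic one in the delocalised anion.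

**Compound list**
1 | 3,4-dimethoxybenzaldehyde | COc1ccc(C=O)cc1OC | starting material
2 | propanal | CCC=O | starting material
3 | (E)-3-(3,4-dimethoxyphenyl)-2-methylprop-2-enal | O=C/C(C)=C/c1ccc(OC)c(OC)c1 | intermediate
4 | ethynylmagnesium bromide | C#C[Mg]Br | starting material
5 | rac-(E)-1-(3,4-dimethoxyphenyl)-2-methylpent-1-en-4-yn-3-ol | C#CC(O)/C(C)=C/c1ccc(OC)c(OC)c1 | intermediate
6 | sodium alkoxide of 5 | [Na+].C#CC([O-])/C(C)=C/c1ccc(OC)c(OC)c1 | intermediate
7 | rac-(E)-1,2-dimethoxy-4-(3-methoxy-2-methylpent-1-en-4-yn-1-yl)benzene | C#CC(OC)/C(C)=C/c1ccc(OC)c(OC)c1 | intermediate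
8 | methyl 3,3-dimethoxypropanoate | COC(=O)CC(OC)OC | starting material
9 | allyl bromide | C=CCBr | starting material
10 | lithium enolate of 8 | [Li+].COC(OC)C=C([O-])OC | intermediate
11 | rac-methyl 2-(dimethoxymethyl)pent-4-enoate | C=CCC(C(OC)OC)C(=O)OC | intermediate
12 | rac-2-(dimethoxymethyl)-N-methoxy-N-methylpent-4-enamide | C=CCC(C(OC)OC)C(=O)N(C)OC | intermediate
13 | lithium acetylide of 7 | [Li]C#CC(OC)/C(C)=C/c1ccc(OC)c(OC)c1 | intermediate
14 | (E)-10-(3,4-dimethoxyphenyl)-4-(dimethoxymethyl)-8-methoxy-9-methyldeca-1,9-dien-6-yn-5-one, stereoisomer mixture at C4 and C8 of the chain | C=CCC(C(OC)OC)C(=O)C#CC(OC)/C(C)=C/c1ccc(OC)c(OC)c1 | intermediate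
15 | (9E)-10-(3,4-dimethoxyphenyl)-8-methoxy-4-(methoxymethylidene)-9-methyldeca-1,9-dien-6-yn-5-one, E/Z at the enol ether | C=CCC(=COC)C(=O)C#CC(OC)/C(C)=C/c1ccc(OC)c(OC)c1 | intermediate
16 | (9E)-10-(3,4-dimethoxyphenyl)-7,8-dimethoxy-4-(methoxymethylidene)-9-methyldeca-1,6,9-trien-5-one, E/Z mixtures | C=CCC(=COC)C(=O)C=C(OC)C(OC)/C(C)=C/c1ccc(OC)c(OC)c1 | intermediate
17 | 3-oxidohexatriene (trienolate) from 16, anion of the ion pair with the catalyst cation | C=CCC(=COC)C([O-])=CC(OC)=C(OC)/C(C)=C/c1ccc(OC)c(OC)c1 | intermediate
18 | 2-allyl-4-[(E)-1-(3,4-dimethoxyphenyl)prop-1-en-2-yl]-3,4,5-trimethoxycyclohexa-1,5-dien-1-olate, C4 as in 19, C3 transient | C=CCC1=C([O-])C=C(OC)[C@@](OC)(/C(C)=C/c2ccc(OC)c(OC)c2)C1OC | intermediate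
19 | (S)-2-allyl-4-[(E)-1-(3,4-dimethoxyphenyl)prop-1-en-2-yl]-4,5-dimethoxycyclohexa-2,5-dien-1-one | C=CCC1=C[C@](OC)(/C(C)=C/c2ccc(OC)c(OC)c2)C(OC)=CC1=O | target

**Step count**
Total step count: 7. Longest linear sequence: 5 (steps 1, 2, 3, 6, 7).

**Steps most likely to fail**

1. Step 7.
 - What may go wrong: The two helical ion-paired transition states may be discriminated only weakly, because the cation sits at the C1 oxide and is remote from C4, and the released methanol loosens the ion pair. Closure at the fully substituted terminus may also be slow, so that the trienolate rests as its fully conjugated prototropic isomer or leaks into the 8π mode.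
 - Fallback (from 14, back at 19): Enantiocontrol by catalysis is given up. 14 is treated with stoichiometric NaOMe in MeOH–THF between rt and 50 °C. These are conditions of the phorone–isophorone type, in which no ion pair has to be preserved and heating is allowed. This should give racemic 2-allyl-4-[(E)-1-(3,4-dimethoxyphenyl)prop-1-en-2-yl]-4,5-dimethoxycyclohexa-2,5-dien-1-one F1. Its enantiomers are separated by preparative SFC on a polysaccharide chiral phase. The S enantiomer, assigned by ECD against calculation, is 19.

2. Step 6.
 - What may go wrong: A proton may be transferred from the α-CH of the amide to the acetylide, followed by loss of methoxide. This turns the amide into an unreactive vinylogous carbamate and returns the alkyne.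
 - Fallback (from 11, back at 14): Acyl substitution is replaced by a redox sequence. 11 is reduced with DIBAL-H in CH2Cl2 at −78 °C to 2-(dimethoxymethyl)pent-4-enal F2. The much more electrophilic aldehyde takes up acetylide 13 at −78 °C to give the propargylic alcohol 10-(3,4-dimethoxyphenyl)-4-(dimethoxymethyl)-8-methoxy-9-methyldeca-1,9-dien-6-yn-5-ol F3. Oxidation of F3 with buffered Dess–Martin periodinane (or MnO2) gives 14.

3. Step 4.
 - What may go wrong: Methoxide may be lost from the enolate by β-elimination before alkylation, and proton exchange may lead to double alkylation.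
 - Fallback (from 9, back at 11): The order of bond formation is inverted, so the allyl group is placed first and the formyl carbon afterwards. 9 alkylates the lithium enolate of methyl acetate to give methyl pent-4-enoate F4, which is also a catalogue compound. Crossed Claisen condensation of F4 with methyl formate (NaH, THF) gives methyl 2-formylpent-4-enoate F5. Acetalisation of F5 with HC(OMe)3 and MeOH under acid catalysis gives 11.

**Further compounds**
F1 | step 7 | racemic 2-allyl-4-[(E)-1-(3,4-dimethoxyphenyl)prop-1-en-2-yl]-4,5-dimethoxycyclohexa-2,5-dien-1-one | C=CCC1=CC(OC)(/C(C)=C/c2ccc(OC)c(OC)c2)C(OC)=CC1=O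
F2 | step 6 | rac-2-(dimethoxymethyl)pent-4-enal | C=CCC(C=O)C(OC)OC
F3 | step 6 | (E)-10-(3,4-dimethoxyphenyl)-4-(dimethoxymethyl)-8-methoxy-9-methyldeca-1,9-dien-6-yn-5-ol, stereoisomer mixture | C=CCC(C(OC)OC)C(O)C#CC(OC)/C(C)=C/c1ccc(OC)c(OC)c1
F4 | step 4 | methyl pent-4-enoate | C=CCCC(=O)OC
F5 | step 4 | rac-methyl 2-formylpent-4-enoate | C=CCC(C=O)C(=O)OC
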